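## Retrosynthetic overview

- Peniophorin is the two-electron oxidation product of its leuco form, a 5,6-dihydroxy-3-aryl-benzofuran-2(3H)-one; the quinone methide is therefore generated last, after BBr3 removal of three methyl ethers.
- The benzofuranone comes from an intermolecular Mukaiyama–Michael addition of the silyl ketene acetal of methyl 4-methoxyphenylacetate to 3-methoxy-5-(4-methoxyphenyl)-2-phenyl-1,4-benzoquinone (forms C3–C3a), followed by lactonisation onto the flanking OH.
- The quinone comes from oxidative demethylation of a 2',3',5'-trimethoxy-p-terphenyl. Its two aryl groups are attached by Suzuki couplings, the second after directed ortho-lithiation/iodination between two OMe groups.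
- The oxygenation pattern and the first coupling handle are bought in 5-bromoveratraldehyde (Baeyer–Villiger, then O-methylation).
- Ring order: all benzene rings are purchased; the lactone ring closes in the Michael/lactonisation step; the quinone methide ring system appears in the final oxidation.

Assumption: the target has no stereocentre, so it is made as the single achiral compound drawn; the one stereocentre that arises on the way (C3 of the benzofuranone intermediates) is racemic and is erased in the last step.

## Route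

Step 1
Reactants: 1 3-bromo-4,5-dimethoxybenzaldehyde
Product: 3 3-bromo-4,5-dimethoxyphenol, via aryl formate 2 (not isolated)
Conditions: mCPBA (1.3 equiv), CH2Cl2, 0 °C to rt; then K2CO3 (10 mol %), MeOH, rt
Reagents that add atoms: mCPBA, O=C(OO)c1cccc(Cl)c1
Why: Baeyer–Villiger oxidation in which the electron-rich aryl group (para-OMe) migrates to give the formate, which methanol transesterifies to the phenol while the aryl bromide is untouched.

Step 2
Reactants: 3 3-bromo-4,5-dimethoxyphenol
Product: 4 1-bromo-2,3,5-trimethoxybenzene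
Conditions: MeI (1.5 equiv), K2CO3 (2 equiv), acetone, reflux
Reagents that add atoms: iodomethane, CI
Why: Williamson O-methylation of the phenoxide (SN2) installs the 1,2,4-trimethoxy pattern that later directs lithiation and serves as the latent quinone.

Step 3
Reactants: 4 1-bromo-2,3,5-trimethoxybenzene; 5 4-methoxyphenylboronic acid
Product: 6 2,3,4',5-tetramethoxy-1,1'-biphenyl
Conditions: Pd(PPh3)4 (3 mol %), K2CO3 (2.5 equiv), toluene/EtOH/H2O, 85 °C
Reagents that add atoms: none
Why: Suzuki–Miyaura coupling of an aryl bromide with only one ortho substituent and a robust, electron-rich boronic acid; the methyl ethers are inert.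

Step 4
Reactants: 6 2,3,4',5-tetramethoxy-1,1'-biphenyl
Product: 8 4-iodo-2,3,4',5-tetramethoxy-1,1'-biphenyl, via aryllithium 7 (not isolated)
Conditions: n-BuLi (1.2 equiv), TMEDA (1.2 equiv), THF, 0 °C, 1.5 h; then I2 (1.4 equiv), THF, −78 °C to rt
Reagents that add atoms: iodine, II; n-butyllithium, [Li]CCCC (supplies the lithium of 7 only)
Why: Directed ortho-metalation removes the C4–H flanked by two methoxy groups (the cooperative site, as in 1,2,4-trimethoxybenzene), and the aryllithium is trapped by iodine.

Step 5
Reactants: 8 4-iodo-2,3,4',5-tetramethoxy-1,1'-biphenyl; 9 phenylboronic acid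
Product: 10 2',3',4,5'-tetramethoxy-1,1':4',1''-terphenyl (central ring: 4-methoxyphenyl at C1', OMe at C2', C3' and C5', phenyl at C4', H at C6')
Conditions: Pd(OAc)2 (2 mol %), SPhos (4 mol %), K3PO4 (3 equiv), toluene/H2O 10:1, 100 °C
Reagents that add atoms: none
Why: Suzuki–Miyaura coupling in which the bulky, electron-rich biarylphosphine SPhos handles the di-ortho-methoxy iodide, and phenylboronic acid does not protodeboronate.

Step 6
Reactants: 10 2',3',4,5'-tetramethoxy-1,1':4',1''-terphenyl
Product: 11 3-methoxy-5-(4-methoxyphenyl)-2-phenylcyclohexa-2,5-diene-1,4-dione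
Conditions: (NH4)2Ce(NO3)6 (2.5 equiv), MeCN/H2O 3:1, 0 °C, 20 min
Reagents that add atoms: water, O
Why: Oxidative demethylation of the para-dimethoxy pair (C2'/C5') of the most electron-rich ring gives the 1,4-quinone with the C3' methoxy retained, while the anisyl ring is much harder to oxidise.

Step 7
Reactants: 12 methyl 4-methoxyphenylacetate
Product: 14 [1-methoxy-2-(4-methoxyphenyl)ethenyl]oxy(trimethyl)silane (E/Z mixture), via lithium enolate 13 (not isolated)
Conditions: LiN(i-Pr)2 (1.1 equiv, commercial solution), THF, −78 °C, 30 min; then Me3SiCl (1.3 equiv), −78 °C to rt; pentane, filter, concentrate, use at once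
Reagents that add atoms: chlorotrimethylsilane, C[Si](C)(C)Cl; lithium diisopropylamide, [Li]N(C(C)C)C(C)C (supplies the lithium of 13 only)
Why: Kinetic ester enolisation followed by O-silylation gives the silyl ketene acetal; its double-bond geometry is irrelevant because that carbon becomes sp3 and later sp2 again.

Step 8
Reactants: 11 3-methoxy-5-(4-methoxyphenyl)-2-phenylcyclohexa-2,5-diene-1,4-dione; 14 [1-methoxy-2-(4-methoxyphenyl)ethenyl]oxy(trimethyl)silane
Product: 17 rac-5-hydroxy-6-methoxy-3,4-bis(4-methoxyphenyl)-7-phenyl-1-benzofuran-2(3H)-one, via silyl Michael adduct 15 (not isolated), via hydroquinone ester 16 (not isolated)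
Conditions: 14 (1.5 equiv), Me3SiOTf (10 mol %), CH2Cl2, −78 to −20 °C; 1 M HCl, THF, rt; then p-TsOH·H2O (10 mol %), toluene, 80 °C; all under Ar
Reagents that add atoms: none
Why: Mukaiyama–Michael addition at the only unsubstituted ring carbon (C6, β to the C4 carbonyl, which the vinylogous-ester OMe does not deactivate) followed by silyl transfer and enolisation gives the hydroquinone, whose OH ortho to the new side chain lactonises under acid; the new C3 stereocentre is racemic and is erased in step 10.

Step 9
Reactants: 17 rac-5-hydroxy-6-methoxy-3,4-bis(4-methoxyphenyl)-7-phenyl-1-benzofuran-2(3H)-one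
Product: 18 rac-5,6-dihydroxy-3,4-bis(4-hydroxyphenyl)-7-phenyl-1-benzofuran-2(3H)-one
Conditions: BBr3 (6 equiv), CH2Cl2, −78 °C to rt, 6 h; MeOH then H2O quench at 0 °C; under Ar, crude used directly
Reagents that add atoms: none
Why: Lewis-acid cleavage of the three aryl methyl ethers (bromide SN2 on the O-methyl of the boron complex) leaves the aryl lactone intact; C3 stays racemic.

Step 10
Reactants: 18 rac-5,6-dihydroxy-3,4-bis(4-hydroxyphenyl)-7-phenyl-1-benzofuran-2(3H)-one
Product: 19 peniophorin, 5-hydroxy-3,4-bis(4-hydroxyphenyl)-7-phenyl-1-benzofuran-2,6-dione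
Conditions: DDQ (1.05 equiv), THF, 0 °C to rt, 30 min, Ar
Reagents that add atoms: none
Why: Quinone dehydrogenation of the catechol bearing an acidic C3–H removes two hydrogens, and the oxidised product settles as the fully conjugated hydroxy quinone methide tautomer, which destroys the C3 stereocentre and gives the achiral target.

## Compound list

1 | 3-bromo-4,5-dimethoxybenzaldehyde (5-bromoveratraldehyde) | COc1cc(C=O)cc(Br)c1OC | starting material
2 | 3-bromo-4,5-dimethoxyphenyl formate | COc1cc(OC=O)cc(Br)c1OC | intermediate (not isolated)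
3 | 3-bromo-4,5-dimethoxyphenol | COc1cc(O)cc(Br)c1OC | intermediate
4 | 1-bromo-2,3,5-trimethoxybenzene | COc1cc(OC)cc(Br)c1OC | intermediate
5 | 4-methoxyphenylboronic acid | COc1ccc(B(O)O)cc1 | starting material
6 | 2,3,4',5-tetramethoxy-1,1'-biphenyl | COc1cc(OC)cc(-c2ccc(OC)cc2)c1OC | intermediate
7 | (2,3,4',5-tetramethoxy-[1,1'-biphenyl]-4-yl)lithium | COc1c([Li])c(OC)cc(-c2ccc(OC)cc2)c1OC | intermediate (not isolated)
8 | 4-iodo-2,3,4',5-tetramethoxy-1,1'-biphenyl | COc1c(I)c(OC)cc(-c2ccc(OC)cc2)c1OC | intermediate
9 | phenylboronic acid | OB(O)c1ccccc1 | starting material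
10 | 2',3',4,5'-tetramethoxy-1,1':4',1''-terphenyl | COc1c(-c2ccccc2)c(OC)cc(-c2ccc(OC)cc2)c1OC | intermediate
11 | 3-methoxy-5-(4-methoxyphenyl)-2-phenylcyclohexa-2,5-diene-1,4-dione | COC1=C(c2ccccc2)C(=O)C=C(c2ccc(OC)cc2)C1=O | intermediate
12 | methyl 4-methoxyphenylacetate | COC(=O)Cc1ccc(OC)cc1 | starting material
13 | lithium 1-methoxy-2-(4-methoxyphenyl)ethen-1-olate | [Li]OC(OC)=Cc1ccc(OC)cc1 | intermediate (not isolated)
14 | [1-methoxy-2-(4-methoxyphenyl)ethenyl]oxy(trimethyl)silane, E/Z mixture | COC(O[Si](C)(C)C)=Cc1ccc(OC)cc1 | intermediate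
15 | methyl 2-[2-hydroxy-4-methoxy-6-(4-methoxyphenyl)-3-phenyl-5-(trimethylsilyloxy)phenyl]-2-(4-methoxyphenyl)acetate, racemic | COC(=O)C(c1ccc(OC)cc1)c1c(O)c(-c2ccccc2)c(OC)c(O[Si](C)(C)C)c1-c1ccc(OC)cc1 | intermediate (not isolated)
16 | methyl 2-[2,5-dihydroxy-4-methoxy-6-(4-methoxyphenyl)-3-phenylphenyl]-2-(4-methoxyphenyl)acetate, racemic | COC(=O)C(c1ccc(OC)cc1)c1c(O)c(-c2ccccc2)c(OC)c(O)c1-c1ccc(OC)cc1 | intermediate (not isolated)
17 | 5-hydroxy-6-methoxy-3,4-bis(4-methoxyphenyl)-7-phenyl-1-benzofuran-2(3H)-one, racemic | O=C1Oc2c(-c3ccccc3)c(OC)c(O)c(-c3ccc(OC)cc3)c2C1c1ccc(OC)cc1 | intermediate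
18 | 5,6-dihydroxy-3,4-bis(4-hydroxyphenyl)-7-phenyl-1-benzofuran-2(3H)-one, racemic | O=C1Oc2c(-c3ccccc3)c(O)c(O)c(-c3ccc(O)cc3)c2C1c1ccc(O)cc1 | intermediate
19 | peniophorin, 5-hydroxy-3,4-bis(4-hydroxyphenyl)-7-phenyl-1-benzofuran-2,6-dione (achiral) | O=C1OC2=C(c3ccccc3)C(=O)C(O)=C(c3ccc(O)cc3)C2=C1c1ccc(O)cc1 | target

## Step count and risks

Total steps: 10. Longest linear sequence: 9 (steps 1–6 and 8–10 from compound 1; step 7 is a one-step side branch that joins at step 8).

Steps most likely to fail:

**Step 8 (Mukaiyama–Michael addition to the hindered quinone).** The risks are 1,2-addition, electron transfer, or a sluggish reaction next to the aryl group. The fallback sets out from 11. Reduction with aqueous Na2S2O4 (EtOAc/H2O, rt, Ar) gives the hydroquinone 3-methoxy-5-(4-methoxyphenyl)-2-phenylbenzene-1,4-diol F1. F1 is then condensed with commercial 4-methoxymandelic acid (p-TsOH·H2O, 1,2-dichloroethane, 80 °C). The stabilised 4-methoxybenzylic cation alkylates the only free ring CH (ortho to OH, para to OMe) in a Friedel–Crafts reaction, and the hydroxy acid lactonises in the same pot. The fallback comes back to the route at 17.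

**Step 6 (oxidative demethylation).** The risks are ortho-quinone formation, nitration, or over-oxidation of the tetramethoxy terphenyl. The fallback sets out from 10. BBr3 (CH2Cl2, −78 °C to rt) strips all four methyl groups to give 6-(4-hydroxyphenyl)-3-phenylbenzene-1,2,4-triol F2. This hydroxyhydroquinone autoxidises on stirring in air-saturated EtOAc/aqueous NaHCO3 to 3-hydroxy-5-(4-hydroxyphenyl)-2-phenylcyclohexa-2,5-diene-1,4-dione F3. Re-methylation of the vinylogous-acid OH and the phenol (Me2SO4, K2CO3, acetone, reflux) comes back to the route at 11.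

**Step 9 (triple demethylation to the air-sensitive leuco tetraphenol).** The fallback sets out from 17 and reverses the order of oxidation and deprotection. PhI(OAc)2 in MeCN/H2O at 0 °C oxidatively demethylates the guaiacol unit to the ortho-quinone, which tautomerises to 5-hydroxy-3,4-bis(4-methoxyphenyl)-7-phenyl-1-benzofuran-2,6-dione F4. BBr3 (CH2Cl2, −78 to 0 °C) then cleaves the two remaining anisole ethers at the stable pigment oxidation level. The fallback comes back to the route at 19 and bypasses 18 and step 10.

## Further compounds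

F1 | step 8 | 3-methoxy-5-(4-methoxyphenyl)-2-phenylbenzene-1,4-diol | COc1c(-c2ccccc2)c(O)cc(-c2ccc(OC)cc2)c1O
F2 | step 6 | 6-(4-hydroxyphenyl)-3-phenylbenzene-1,2,4-triol | Oc1c(-c2ccccc2)c(O)cc(-c2ccc(O)cc2)c1O
F3 | step 6 | 3-hydroxy-5-(4-hydroxyphenyl)-2-phenylcyclohexa-2,5-diene-1,4-dione | OC1=C(c2ccccc2)C(=O)C=C(c2ccc(O)cc2)C1=O
F4 | step 9 | 5-hydroxy-3,4-bis(4-methoxyphenyl)-7-phenyl-1-benzofuran-2,6-dione | O=C1OC2=C(c3ccccc3)C(=O)C(O)=C(c3ccc(OC)cc3)C2=C1c1ccc(OC)cc1
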